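**Retrosynthetic overview** (labdane numbering: C10 = quaternary ring-fusion carbon carrying C20H2OAc, C9 = ring-B CH carrying the side chain, C7=C8 = ring-B alkene)

1. End game: angelate on the equatorial 2α-OH; the cis-2α,3α-diol from a C2=C3 silyl enol ether (Rubottom oxidation, then bulky hydride); the C20 acetate from a C20 carboxyl.
2. Enabling feature: ring B contains the γ,δ-unsaturated acid pattern C20(oxidised)–C10(quaternary)–C9–C8=C7, and C7 is tied back to C10 through C6–C5. Ring B is therefore opened at C9–C10 to a δ-lactone O–C7–C6–C5–C10–C20(=O) bearing an (E)-C8=C9 alkenyl arm at C7 (Ireland–Claisen lactone-to-carbocycle transform; C7 chirality goes to C9 and C10).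
3. Ring A is built onto the unsaturated lactone by a formal [4+2] with Me2C=C(OSiR3)–CH=CH2 (bonds C4–C5 and C1–C10), anti to the C7 substituent, which also delivers the C2=C3 enol ether. Ring order: δ-lactone (temporary ring), then ring A, then ring B (the lactone ring is consumed).
4. The 6-alkenyl-5,6-dihydropyran-2-one comes from (R)-linalool (C7–C9, C11–C17, including C13) by allylic oxidation, asymmetric propargylation, carboxylation and semi-hydrogenation.

Key step: step 8

Assumption: (R)-(−)-linalool of high enantiomeric purity and 4-methylpent-1-en-3-one are taken as purchasable; the C13 centre of the target has the configuration of (R)-linalool.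

**Route**

Step 1
Reactants: 1 (R)-(−)-linalool
Product: 2 (3R)-3,7-dimethyl-3-(triethylsilyloxy)octa-1,6-diene
Conditions: Et3SiOTf, 2,6-lutidine, CH2Cl2, −78 to 0 °C
Reagents that add atoms: triethylsilyl trifluoromethanesulfonate, CC[Si](CC)(CC)OS(=O)(=O)C(F)(F)F
Why: Silyl triflate silylation of a hindered tertiary alcohol is reliable and masks the C13 hydroxyl (which would otherwise add to the later enal and lactone acceptors) without touching the stereocentre.

Step 2
Reactants: 2 linalool triethylsilyl ether
Product: 4 (2E,6R)-2,6-dimethyl-6-(triethylsilyloxy)octa-2,7-dienal, via allylic alcohol 3 (not isolated)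
Conditions: SeO2 (0.3 equiv), t-BuOOH, CH2Cl2, 0 °C to rt; filter, then MnO2, CH2Cl2, rt
Reagents that add atoms: tert-butyl hydroperoxide, CC(C)(C)OO (terminal oxidant; the oxygen is passed on through SeO2, O=[Se]=O)
Why: Riley allylic oxidation (ene reaction then [2,3]-shift) attacks the (E)-methyl group of the trisubstituted alkene, the vinyl group having no allylic hydrogen, and MnO2 then oxidises the allylic alcohol to the (E)-enal whose geometry later fixes C9.

Step 3
Reactants: 4 (E)-enal
Product: 5 (4S,5E,9R)-5,9-dimethyl-9-(triethylsilyloxy)undeca-5,10-dien-1-yn-4-ol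
Conditions: allenylboronic acid pinacol ester (1.5 equiv), (S)-TRIP [(S)-3,3'-bis(2,4,6-triisopropylphenyl)-1,1'-binaphthyl-2,2'-diyl hydrogen phosphate, 10 mol %], 4 Å MS, toluene, −20 °C
Reagents that add atoms: allenylboronic acid pinacol ester, C=C=CB1OC(C)(C)C(C)(C)O1
Why: Chiral phosphoric acid-catalysed propargylboration (SE2' transfer from the allenylboronate through a closed six-membered transition state held by the phosphate) should add to the Si face of the enal and set the 4S carbinol, the future C7, the (S) catalyst being the antipode expected for this sense by analogy with aryl and alkenyl aldehydes.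

Step 4
Reactants: 5 homopropargylic alcohol
Product: 6 (5S,6E,10R)-5-hydroxy-6,10-dimethyl-10-(triethylsilyloxy)dodeca-6,11-dien-2-ynoic acid
Conditions: n-BuLi (2.2 equiv), THF, −78 °C; CO2 (gas), −78 to 0 °C; cold 0.5 M HCl to pH 3
Reagents that add atoms: carbon dioxide, O=C=O
Why: Carboxylation of the lithium acetylide of the dianion (the alkoxide is carbonated only reversibly and is released on acidification) adds the future C20 without affecting the carbinol centre.

Step 5
Reactants: 6 hydroxy ynoic acid
Product: 8 (6S)-6-[(2E,6R)-6-methyl-6-(triethylsilyloxy)octa-2,7-dien-2-yl]-5,6-dihydro-2H-pyran-2-one, via Z-hydroxy acid 7 (not isolated)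
Conditions: H2 (1 atm), Pd/CaCO3 poisoned with Pb(OAc)2 (Lindlar catalyst), quinoline, EtOAc, rt; filter, then PPTS (cat.), CH2Cl2, rt
Reagents that add atoms: none
Why: Lindlar semi-hydrogenation reduces the ynoic acid to the (Z)-enoic acid much faster than it touches the hindered vinyl and trisubstituted alkenes, and the (Z)-5-hydroxy acid lactonises under mild acid catalysis with C7 unchanged.

Step 6
Reactants: 9 4-methylpent-1-en-3-one
Product: 10 tert-butyl(dimethyl)[(4-methylpenta-1,3-dien-3-yl)oxy]silane
Conditions: t-BuMe2SiOTf, Et3N, CH2Cl2, 0 °C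
Reagents that add atoms: tert-butyldimethylsilyl trifluoromethanesulfonate, CC(C)(C)[Si](C)(C)OS(=O)(=O)C(F)(F)F
Why: Soft enolisation (silyl triflate and amine) of a ketone with a single enolisable position, the isopropyl CH, can give only this 2-silyloxydiene.

Step 7
Reactants: 8 dihydropyranone; 10 silyloxydiene
Product: 11 (3S,4aR,8aR)-6-(tert-butyldimethylsilyloxy)-5,5-dimethyl-3-[(2E,6R)-6-methyl-6-(triethylsilyloxy)octa-2,7-dien-2-yl]-3,4,4a,5,8,8a-hexahydro-1H-isochromen-1-one
Conditions: t-BuMe2SiNTf2 (10 mol %), equimolar partners, CH2Cl2, −78 to −40 °C; Et3N quench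
Reagents that add atoms: none
Why: Silyl triflimide-catalysed formal Diels–Alder reaction (Mukaiyama–Michael addition followed by intramolecular Mukaiyama–Michael ring closure, so that the hindered diene need not reach an s-cis geometry; the catalyst is preformed from Tf2NH and allyl(tert-butyl)dimethylsilane, so that no diene is spent on it, the partners are used 1:1 and every atom of both ends in 11) joins the nucleophilic CMe2 terminus to the lactone β-carbon C5 by axial attack anti to the pseudo-equatorial C7 alkenyl group, which sets C5 trans to C7, then closes C1–C10 to the cis-fused lactone and returns the C2=C3 silyl enol ether.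

Step 8
Reactants: 11 bicyclic lactone
Product: 14 (13R)-3-(tert-butyldimethylsilyloxy)-13-(triethylsilyloxy)labda-2,7,14-trien-20-oic acid, via silyl ketene acetal 12 (not isolated), via trimethylsilyl ester 13 (not isolated)
Conditions: LiN(i-Pr)2 (1.3 equiv), Me3SiCl/Et3N (premixed, 3 equiv), THF, −78 °C to rt; solvent switch to toluene, 105 °C; pH 7 buffer/MeOH work-up
Reagents that add atoms: none
Why: Kinetic deprotonation of the only acidic C–H (C10–H; the ketone is masked as its silyl enol ether) with in-situ silylation gives the lactone silyl ketene acetal 12 (C10=C20), whose allyl vinyl ether array C10=C20–O–C7–C8=C9 undergoes a concerted suprafacial [3,3]-sigmatropic shift that makes C9–C10, breaks O–C7 and moves the double bond to C7=C8. The closest known reaction type is the Ireland–Claisen rearrangement of alkenyl-substituted lactone enolates to cycloalkenecarboxylic acids (lactone-to-carbocycle ring contraction, also known as the dioxanone-to-dihydropyran variant). Ring B (C5–C6–C7–C8–C9–C10) is closed through a bicyclo[2.2.2]-like boat transition state in which the six-membered lactone is the tether; the lactone ring is consumed and its carbonyl becomes the axial C20 carboxyl. The quaternary C10 is controlled by the C7 carbinol centre, because the alkenyl arm can reach only the enolate face on which it sits, the face cis to H5 and anti to C4, so that C20 ends trans to H5 (trans-decalin); C9 is controlled by the (E) geometry of C8=C9, which places C11 outside and H9 inside the boat. The step needs enolisation at C10 only and no ketene-type fragmentation of the lactone enolate, which the absence of any other acidic hydrogen and trapping at −78 °C with premixed Me3SiCl/Et3N should secure; the intended allyl vinyl ether is the only [3,3] array in 12. The trimethylsilyl ester 13 is hydrolysed on neutral work-up, while the tert-butyldimethylsilyl enol ether and the triethylsilyl ether stay in place.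

Step 9
Reactants: 14 carboxylic acid
Product: 15 (13R)-3-(tert-butyldimethylsilyloxy)-13-(triethylsilyloxy)labda-2,7,14-trien-20-ol
Conditions: LiAlH4, THF, 0 °C to reflux; H2O/aq NaOH work-up
Reagents that add atoms: none
Why: LiAlH4 reduction of the hindered carboxylic acid to the neopentyl primary alcohol leaves the silyl enol ether, the silyl ether and the isolated alkenes untouched, and no stereocentre is involved.

Step 10
Reactants: 15 primary alcohol
Product: 16 (13R)-3-(tert-butyldimethylsilyloxy)-13-(triethylsilyloxy)labda-2,7,14-trien-20-yl acetate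
Conditions: Ac2O, pyridine, DMAP (cat.), CH2Cl2, rt
Reagents that add atoms: acetic anhydride, CC(=O)OC(C)=O
Why: DMAP-catalysed acetylation of the only free hydroxyl installs the C20 acetate before any other hydroxyl is unmasked.

Step 11
Reactants: 16 acetate
Product: 18 (13R)-2α,13-dihydroxy-3-oxolabda-7,14-dien-20-yl acetate, via silyloxy epoxide 17 (not isolated)
Conditions: dimethyldioxirane (1.05 equiv, acetone), CH2Cl2, −78 to −40 °C; concentrate, then HF·pyridine, THF/pyridine, 0 °C to rt
Reagents that add atoms: dimethyldioxirane, CC1(C)OO1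
Why: Rubottom oxidation: the electron-rich silyl enol ether is epoxidised by the dioxirane far faster than the trisubstituted and monosubstituted alkenes and from the α face, away from the axial C10 acetoxymethyl and 4β-methyl groups, so that fluoride-induced opening gives the equatorial 2α-hydroxy ketone while the same HF·pyridine treatment cleaves the tertiary triethylsilyl ether.

Step 12
Reactants: 18 hydroxy ketone
Product: 19 (13R)-2α,3α,13-trihydroxylabda-7,14-dien-20-yl acetate
Conditions: K[HB(sec-Bu)3] (3.5 equiv), THF, −78 °C; sat. aq NH4Cl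
Reagents that add atoms: none
Why: Reduction of a 4,4-dimethyl-3-ketone with a bulky trialkylborohydride proceeds by equatorial attack from the β face, as with 3-oxo triterpenoids, and should give the axial 3α-alcohol cis to the 2α-hydroxyl, while the acetate survives at −78 °C.

Step 13
Reactants: 19 triol acetate
Product: 20 (2R,3S,5R,9S,10S,13R)-20-acetoxy-3α,13-dihydroxylabda-7,14-dien-2α-yl (Z)-2-methylbut-2-enoate
Conditions: angelic acid (1.5 equiv), 2,4,6-trichlorobenzoyl chloride (1.5 equiv), Et3N, toluene, rt; then 19, toluene, 75 °C (no DMAP)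
Reagents that add atoms: angelic acid [(Z)-2-methylbut-2-enoic acid], C/C=C(/C)C(=O)O
Why: Yamaguchi-type esterification through the 2,4,6-trichlorobenzoic mixed anhydride without a nucleophilic catalyst transfers the angeloyl group without Z to E isomerisation and should acylate the equatorial 2α-hydroxyl in preference to the axial neopentyl 3α-hydroxyl and the tertiary 13-hydroxyl.

**Compound list**

1 | (R)-(−)-linalool, (3R)-3,7-dimethylocta-1,6-dien-3-ol | CC(C)=CCC[C@@](C)(O)C=C | starting material
2 | (3R)-3,7-dimethyl-3-(triethylsilyloxy)octa-1,6-diene | CC(C)=CCC[C@@](C)(O[Si](CC)(CC)CC)C=C | intermediate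
3 | (2E,6R)-2,6-dimethyl-6-(triethylsilyloxy)octa-2,7-dien-1-ol (not isolated) | OC/C(C)=C/CC[C@@](C)(O[Si](CC)(CC)CC)C=C | intermediate
4 | (2E,6R)-2,6-dimethyl-6-(triethylsilyloxy)octa-2,7-dienal | O=C/C(C)=C/CC[C@@](C)(O[Si](CC)(CC)CC)C=C | intermediate
5 | (4S,5E,9R)-5,9-dimethyl-9-(triethylsilyloxy)undeca-5,10-dien-1-yn-4-ol | C#CC[C@H](O)/C(C)=C/CC[C@@](C)(O[Si](CC)(CC)CC)C=C | intermediate
6 | (5S,6E,10R)-5-hydroxy-6,10-dimethyl-10-(triethylsilyloxy)dodeca-6,11-dien-2-ynoic acid | OC(=O)C#CC[C@H](O)/C(C)=C/CC[C@@](C)(O[Si](CC)(CC)CC)C=C | intermediate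
7 | (2Z,5S,6E,10R)-5-hydroxy-6,10-dimethyl-10-(triethylsilyloxy)dodeca-2,6,11-trienoic acid (not isolated) | OC(=O)/C=C\C[C@H](O)/C(C)=C/CC[C@@](C)(O[Si](CC)(CC)CC)C=C | intermediate
8 | (6S)-6-[(2E,6R)-6-methyl-6-(triethylsilyloxy)octa-2,7-dien-2-yl]-5,6-dihydro-2H-pyran-2-one | O=C1C=CC[C@H](O1)/C(C)=C/CC[C@@](C)(O[Si](CC)(CC)CC)C=C | intermediate
9 | 4-methylpent-1-en-3-one (isopropyl vinyl ketone) | C=CC(=O)C(C)C | starting material
10 | tert-butyl(dimethyl)[(4-methylpenta-1,3-dien-3-yl)oxy]silane | C=CC(O[Si](C)(C)C(C)(C)C)=C(C)C | intermediate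
11 | (3S,4aR,8aR)-6-(tert-butyldimethylsilyloxy)-5,5-dimethyl-3-[(2E,6R)-6-methyl-6-(triethylsilyloxy)octa-2,7-dien-2-yl]-3,4,4a,5,8,8a-hexahydro-1H-isochromen-1-one (cis-fused; C5 substituent of the carbocycle anti to the C3 alkenyl group) | O=C1O[C@H](/C(C)=C/CC[C@@](C)(O[Si](CC)(CC)CC)C=C)C[C@@H]2[C@H]1CC=C(O[Si](C)(C)C(C)(C)C)C2(C)C | intermediate
12 | trimethylsilyl ketene acetal of 11 (C1=C8a double bond, 1-OSiMe3; C3 and C4a as in 11; not isolated) | C[Si](C)(C)OC1=C2CC=C(O[Si](C)(C)C(C)(C)C)C(C)(C)[C@@H]2C[C@H](O1)/C(C)=C/CC[C@@](C)(O[Si](CC)(CC)CC)C=C | intermediate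
13 | trimethylsilyl (13R)-3-(tert-butyldimethylsilyloxy)-13-(triethylsilyloxy)labda-2,7,14-trien-20-oate (not isolated) | C=C[C@](C)(O[Si](CC)(CC)CC)CC[C@H]1C(C)=CC[C@H]2C(C)(C)C(O[Si](C)(C)C(C)(C)C)=CC[C@]12C(=O)O[Si](C)(C)C | intermediate
14 | (13R)-3-(tert-butyldimethylsilyloxy)-13-(triethylsilyloxy)labda-2,7,14-trien-20-oic acid (5α-H, 9α-H, 10β-CO2H) | C=C[C@](C)(O[Si](CC)(CC)CC)CC[C@H]1C(C)=CC[C@H]2C(C)(C)C(O[Si](C)(C)C(C)(C)C)=CC[C@]12C(O)=O | intermediate
15 | (13R)-3-(tert-butyldimethylsilyloxy)-13-(triethylsilyloxy)labda-2,7,14-trien-20-ol | C=C[C@](C)(O[Si](CC)(CC)CC)CC[C@H]1C(C)=CC[C@H]2C(C)(C)C(O[Si](C)(C)C(C)(C)C)=CC[C@]12CO | intermediate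
16 | (13R)-3-(tert-butyldimethylsilyloxy)-13-(triethylsilyloxy)labda-2,7,14-trien-20-yl acetate | C=C[C@](C)(O[Si](CC)(CC)CC)CC[C@H]1C(C)=CC[C@H]2C(C)(C)C(O[Si](C)(C)C(C)(C)C)=CC[C@]12COC(C)=O | intermediate
17 | (13R)-3β-(tert-butyldimethylsilyloxy)-2α,3α-epoxy-13-(triethylsilyloxy)labda-7,14-dien-20-yl acetate (not isolated) | C=C[C@](C)(O[Si](CC)(CC)CC)CC[C@H]1C(C)=CC[C@H]2C(C)(C)[C@]3(O[Si](C)(C)C(C)(C)C)O[C@@H]3C[C@]12COC(C)=O | intermediate
18 | (13R)-2α,13-dihydroxy-3-oxolabda-7,14-dien-20-yl acetate | C=C[C@](C)(O)CC[C@H]1C(C)=CC[C@H]2C(C)(C)C(=O)[C@H](O)C[C@]12COC(C)=O | intermediate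
19 | (13R)-2α,3α,13-trihydroxylabda-7,14-dien-20-yl acetate | C=C[C@](C)(O)CC[C@H]1C(C)=CC[C@H]2C(C)(C)[C@H](O)[C@H](O)C[C@]12COC(C)=O | intermediate
20 | (2R,3S,5R,9S,10S,13R)-20-acetoxy-3α,13-dihydroxylabda-7,14-dien-2α-yl (Z)-2-methylbut-2-enoate (CNP0171655.1) | C=C[C@](C)(O)CC[C@H]1C(C)=CC[C@H]2C(C)(C)[C@H](O)[C@H](OC(=O)/C(C)=C\C)C[C@]12COC(C)=O | target

**Summary**

Total step count: 13. Longest linear sequence: 12 steps (from 1 through steps 1–5 and 7–13; step 6 is a one-step side branch).

Steps most likely to fail:

Step 7. The strongly Lewis acidic silyl triflimide may ionise the tertiary allylic silyl ether or start cation–olefin reactions in the side chain. The sequence may also stall after the first Michael addition because of congestion at the CMe2 terminus, leaving conversion incomplete at equimolar stoichiometry. Fallback (anionic Michael–Michael annulation instead of the acid-catalysed cycloaddition), setting out from 8 and 9: LiN(SiMe3)2 (THF, −78 °C) converts 9 into its cross-conjugated lithium dienolate. Addition of 8 should give conjugate addition at C5 anti to the alkenyl group, followed by intramolecular Michael closure of the lactone enolate onto the vinyl ketone, leading after NH4Cl quench to the bicyclic keto lactone (3S,4aR,8aR)-5,5-dimethyl-3-[(2E,6R)-6-methyl-6-(triethylsilyloxy)octa-2,7-dien-2-yl]hexahydro-1H-isochromene-1,6(5H)-dione F1. Soft enolisation of its ketone, whose only α-hydrogens are at C2 (t-BuMe2SiOTf, Et3N, CH2Cl2, 0 °C), returns to the route at 11.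

Step 8. Enolisation at the congested C10–H may be incomplete, or the lithium lactone enolate may fragment (ketene formation, ring opening) before it is silylated, so that the rearrangement never starts. Fallback (neutral thermal Claisen rearrangement of a cyclic enol ether, the 2-alkenyl-3,4-dihydro-2H-pyran to cyclohex-3-enecarbaldehyde reaction, which needs no enolate), setting out from 11: (i-Bu)2AlH (CH2Cl2, −78 °C) gives the lactol (3S,4aR,8aR)-6-(tert-butyldimethylsilyloxy)-5,5-dimethyl-3-alkenyl-hexahydro-1H-isochromen-1-ol F2 (anomeric mixture). Dehydration (MsCl, Et3N, THF, 0 °C to reflux) gives the cyclic enol ether with the C10=C20 double bond, the 4,4a,5,8-tetrahydro-3H-isochromene F3. Heating (decane, 190 °C, sealed base-washed glass) should rearrange it through the same boat array and with the same stereochemical course to (13R)-3-(tert-butyldimethylsilyloxy)-13-(triethylsilyloxy)labda-2,7,14-trien-20-al F4. NaBH4 (MeOH, 0 °C) reduces the aldehyde and the route is rejoined at 15.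

Step 12. Facial selectivity of the hydride addition may be poor (axial attack from the α face giving the 3β-alcohol, that is the trans-diol), or the acetate may be attacked on prolonged exposure. Fallback (enzyme-controlled instead of substrate-controlled reduction), setting out from 18 and returning at 19: an NADPH-dependent ketoreductase of the 3α-hydroxysteroid dehydrogenase (aldo-keto reductase) class, chosen from a panel for hydride delivery to the β face of C3, in phosphate buffer pH 7/DMSO with glucose and glucose dehydrogenase for cofactor recycling at 30 °C. This fallback makes no new compound (F0).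

**Further compounds**

F1 | step 7 | (3S,4aR,8aR)-5,5-dimethyl-3-[(2E,6R)-6-methyl-6-(triethylsilyloxy)octa-2,7-dien-2-yl]hexahydro-1H-isochromene-1,6(5H)-dione | O=C1O[C@H](/C(C)=C/CC[C@@](C)(O[Si](CC)(CC)CC)C=C)C[C@@H]2[C@H]1CCC(=O)C2(C)C
F2 | step 8 | (3S,4aR,8aR)-6-(tert-butyldimethylsilyloxy)-5,5-dimethyl-3-[(2E,6R)-6-methyl-6-(triethylsilyloxy)octa-2,7-dien-2-yl]-3,4,4a,5,8,8a-hexahydro-1H-isochromen-1-ol (anomeric mixture) | OC1O[C@H](/C(C)=C/CC[C@@](C)(O[Si](CC)(CC)CC)C=C)C[C@@H]2[C@H]1CC=C(O[Si](C)(C)C(C)(C)C)C2(C)C
F3 | step 8 | 6-(tert-butyldimethylsilyloxy)-5,5-dimethyl-3-[(2E,6R)-6-methyl-6-(triethylsilyloxy)octa-2,7-dien-2-yl]-4,4a,5,8-tetrahydro-3H-isochromene (C1=C8a enol ether; C3 and C4a as in 11) | C1=C2CC=C(O[Si](C)(C)C(C)(C)C)C(C)(C)[C@@H]2C[C@H](O1)/C(C)=C/CC[C@@](C)(O[Si](CC)(CC)CC)C=C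
F4 | step 8 | (13R)-3-(tert-butyldimethylsilyloxy)-13-(triethylsilyloxy)labda-2,7,14-trien-20-al | C=C[C@](C)(O[Si](CC)(CC)CC)CC[C@H]1C(C)=CC[C@H]2C(C)(C)C(O[Si](C)(C)C(C)(C)C)=CC[C@]12C=O
F0 | step 12 | none | none
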